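## Structural features

The target is a hexacyclic biflavonoid. A 5,7-dihydroxychroman-4-one (rings A and C) is fused through its C2–C3 bond to a dihydrofuran (ring F). The benzo part of that furan is ring D of a (2''S)-flavan, whose pyran ring carries the 4-hydroxyphenyl ring E; a second 4-hydroxyphenyl group (ring B) sits on C2.

C2 is a fully substituted mixed ketal carbon (O1, O7'', ring B, C3). C3 is a tertiary carbinol flanked by the C4 ketone and by C8'' of ring D. These two contiguous quaternary stereocentres are (2R,3R), which is the cis-fused 5/6 junction, so once C3 is set, C2 follows. The third stereocentre, C2'' (S), lies on the far side of ring D and cannot be expected to steer chemistry at C2/C3.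

The fragile elements are:
- the diaryl ketal at C2 (ionisable in acid);
- the tertiary alpha-ketol at C3 (acyl or aryl shift);
- the phloroglucinol-type rings A and D (oxidation, electrophilic attack at the free C6'' position);
- the C2''–O1'' benzylic ether para to an oxygenated aryl ring (acid-promoted ionisation with loss of configuration).

The real difficulty is twofold. The C3–C8'' bond joins a quaternary carbon to an arene carbon with two ortho oxygen substituents, and the absolute sense of the C2/C3 pair must be imposed by a reagent.

The key step exploits the fact that C8'' sits on the carbon alpha to the C4 carbonyl, so rings A, C and D form a 3-arylchromanone (isoflavonoid) array. Ring D can therefore be attached first to the future C2 as the aryl group of a chalcone and moved to C3 by an oxidative 1,2-aryl shift. The congested C3–C8'' bond then results from an intramolecular migration that starts from an easily placed 8''-formyl group.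

## Logic of the disconnections

**21 ⇒ 20.** The four O–CH2Ph bonds at O5, O7, O4' and O4''' are cut. Benzyl ethers survive hydroxide, organolithium and organozinc reagents, trivalent thallium and dilute acid, and they leave under neutral hydrogenolysis, which exposes the C2 ketal and C3 ketol to neither acid nor base. The gain is that every oxidant in the route meets masked phenols. The demand is that hydrogenolysis stop before the hindered benzylic C2–O, C3–O and C2''–O1'' bonds react.

**20 ⇒ 18 (through 19).** The C2–O7'' and C3–O bonds are cut, which removes ring F and both quaternary stereocentres and leaves a planar 2,3-diarylchromone. The two bonds are the two ends of one oxygen transfer to C2=C3: oxygen on C3, then capture of the C2 cation by the ring D phenol. The forward step must deliver oxygen to one face under reagent control and must not oxidise ring D. The ring D phenols are therefore still masked in 18 and are released by acid only after the oxygen is in place (19).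

**18 ⇒ 15 + 16.** The C2–C1' bond is cut. C2–H is the only C–H bond left on the pyranone ring of 15 and is acidic, so ring B can be added late by metalation and cross-coupling with 16. The demand is selective metalation at C2 and a coupling that tolerates the di-ortho-substituted ring D next to it.

**15 ⇒ 13 (through 14), the key disconnection.** The O1–C2 and C3–C8'' bonds are cut, and ring D is returned to the carbon that becomes C2. The most congested bond of the molecule becomes the product of an intramolecular 1,2-aryl shift, and ring D becomes the aldehyde-derived aryl group of a 2'-hydroxychalcone. The demands are aryl rather than hydride migration, an oxidant that spares two trioxygenated arenes, and acid mild enough for the acetal protecting groups and for C2''. Two changes to the design of 13 serve these demands: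
- both ring D phenols (O5'' and O7'') carry methoxymethyl groups, so they never have to be told apart and are freed together in the step that closes ring F;
- ring C is closed from 14 with a weak acid after the HNO3 of the oxidation has been neutralised.

**13 ⇒ 12 + 2.** The C(alpha)=C(beta) bond of the enone is cut (aldol condensation). This divides the molecule into its ring A half and its flavan half. The forward step must cope with a di-ortho-substituted, electron-rich aldehyde.

**2 ⇒ 1.** Two O–CH2Ph bonds are cut. The chelated phenol must stay free, which its hydrogen bond to the ketone ensures.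

**12 ⇒ 10 ⇒ 9.** The C8''–CHO bond is cut through the C8''–Br bond. Halogenation followed by halogen–metal exchange is run cold and without acid, unlike direct formylation. The demand is attack at C8'' and not at C6''.

**9 ⇒ 8.** The O1''–C2'' bond is cut. The flavan stereocentre becomes a benzylic carbinol, and the forward ring closure must proceed with clean inversion.

**8 ⇒ 7 ⇒ 6.** The carbinol C–H bond and the two C–H bonds of the ethylene bridge are removed in turn. The stereocentre is traced to a prochiral aryl ketone (catalyst-controlled hydride transfer) and the saturated chain to an enone. The alkene reduction must spare the benzyl ether.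

**6 ⇒ 4 + 5.** The C(alpha)=C(beta) bond is cut (aldol condensation), giving a salicylaldehyde and an acetophenone.

**4 ⇒ 3.** Two O–CH2OCH3 bonds are cut. As in 2, the phenol chelated to the carbonyl group stays free; it later becomes O1''.

## Other disconnections considered

**Alternative 1:** The cut is C3–O plus C2–O7'' (ring F) of the pentabenzyl ether A1, leading back to the 3-(7''-hydroxyflavan-8''-yl)flavone A2. The forward key step would be an enantioselective epoxidation of C2=C3 of A2, with the free 7''-phenol capturing the opening epoxide at C2.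
- In favour: both quaternary stereocentres and ring F would arise in one operation from a flat, storable flavone. The phenol is in place, so a labile 2-aryl epoxide would be intercepted at once.
- Against: it disconnects the last ring only and leaves the C3–C8'' bond of A2 unsolved. The electron-rich free phenol of ring D would face an electrophilic oxidant. Catalyst control over a tetrasubstituted alkene is not assured.
- Comparison: A1 differs from 20 only by a benzyl group at O5'', and the ring F closure is the same event as in step 12. On the stereochemical problem the two are equal. Alternative 1 is the better on the lifetime of the epoxide (immediate capture). The chosen sequence is the better on chemoselectivity, since no free phenol is present with the oxidant. The step count after the flavone is equal. Alternative 1 needs O5'' and O7'' to be distinguished, which the chosen design avoids. The chosen key step supplies the flavone that this alternative takes for granted.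

**Alternative 2:** The cut is C4–C4a, C3–C4 and C2–O7''. The aryl iodide A4, CO and the 8''-alkynyl-7''-hydroxyflavan A5 would be joined by a palladium-catalysed carbonylative annulation to the 3-aroyl-2-arylbenzofuran A3. Removal of the MOM group and a dearomatising oxidation of the furan C2=C3 bond, with closure of O1–C2 by the ring A phenol, would then lead to A1.
- In favour: three bonds and ring F would form in one convergent step. The C3–C8'' bond would come from an unhindered Sonogashira coupling. Ring B would arrive with the alkyne, and no thallium is needed. In step economy and convergence this alternative is the better, because formylation, aldol condensation, rearrangement and C2 arylation are replaced by an alkynylation and one coupling.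
- Against: A4 is di-ortho-oxygenated, so acyl-palladium formation would compete with non-carbonylative annulation and with simple cycloisomerisation of A5. The later oxidation would have to attack a furan deactivated by the 3-aroyl group. Ring C would then have to form by six-ring capture at C2.
- Comparison: the stereochemical problem (face selection on a planar tetrasubstituted alkene) is equal. The chosen plan is longer and linear, but each of its C–C bond formations belongs to a well-used reaction class. Alternative 2 is the weaker in the predictability of its two late steps.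

**Alternative 3:** The cut is C3–O and C2–O1 (ring C) of the 3-hydroxyflavanone A6, leading back to the alpha-(flavan-8''-yl)-2'-hydroxychalcone A7. The forward key step would be a catalytic asymmetric nucleophilic epoxidation followed by 6-endo opening of the epoxide at C2 by the 2'-phenoxide (Algar–Flynn–Oyamada logic).
- In favour: the C3 carbinol would be set by a peroxide-based, nucleophilic epoxidation that leaves electron-rich arenes alone. On chemoselectivity of the oxygenation this is the better. Ring B would come from a simple aldehyde, so no C2 arylation is needed, and no thallium.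
- Against: A7 requires a ketone that already carries ring D on its alpha carbon, so the congested C3–C8'' bond must still be made by other means. Condensation next to a di-ortho-substituted aryl group is hindered and gives an alkene of uncertain geometry. Asymmetric epoxidation of alpha-aryl, trisubstituted enones has far less backing than that of simple chalcones. A 6'-alkoxy group is the feature that diverts this cyclisation towards 5-exo opening at the alpha carbon. A6 still has C2–H, so a further oxidation at C2, next to the oxidisable flavan, is needed before O7'' can close ring F, and the C2 stereocentre just made is then erased.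
- Comparison: on the mechanism of C3 oxygenation alternative 3 is equal or better. On structure it stops one oxidation level short. On step economy it is no shorter, because of the extra C2 oxidation and the separate synthesis of the alpha-aryl ketone.

Key step: step 10

Remark on the chemistry (assumption): the facial preference of the catalyst of step 12, (R,R)-Mn(salen)Cl = chloro[(R,R)-N,N'-bis(3,5-di-tert-butylsalicylidene)cyclohexane-1,2-diaminato]manganese, on this tetrasubstituted chromone is assumed and not known; the (S,S) catalyst is the direct replacement if the preference is the opposite. 4'-(Benzyloxy)acetophenone 5 is taken as a commercial starting material.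

## Route

Step 1
Reactants: 1 2',4',6'-trihydroxyacetophenone
Product: 2 1-[2-hydroxy-4,6-bis(benzyloxy)phenyl]ethanone
Conditions: BnBr (2.1 equiv), K2CO3, DMF, rt
Reagents that add atoms: benzyl bromide, BrCc1ccccc1
Why: Williamson etherification; the 2'-OH is held in a hydrogen bond to the ketone and stays free with two equivalents of benzyl bromide, leaving exactly the phenol needed later for ring C.

Step 2
Reactants: 3 2,4,6-trihydroxybenzaldehyde
Product: 4 2-hydroxy-4,6-bis(methoxymethoxy)benzaldehyde
Conditions: MOMCl (2.2 equiv), iPr2NEt, CH2Cl2, 0 °C to rt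
Reagents that add atoms: chloromethyl methyl ether, COCCl
Why: Chelation-controlled O-alkylation; the two non-chelated phenols react and the OH hydrogen-bonded to the aldehyde remains, which later becomes O1'' of the flavan.

Step 3
Reactants: 4 2-hydroxy-4,6-bis(methoxymethoxy)benzaldehyde; 5 1-[4-(benzyloxy)phenyl]ethanone
Product: 6 (E)-1-[4-(benzyloxy)phenyl]-3-[2-hydroxy-4,6-bis(methoxymethoxy)phenyl]prop-2-en-1-one
Conditions: KOH (50 % aq.), EtOH, rt; AcOH to pH 7
Reagents that add atoms: none
Why: Claisen–Schmidt condensation; aldol addition and E1cB dehydration give the E enone, and the neutral work-up avoids acid-induced cyclisation of the 2-hydroxychalcone to a flavylium salt.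

Step 4
Reactants: 6 (E)-1-[4-(benzyloxy)phenyl]-3-[2-hydroxy-4,6-bis(methoxymethoxy)phenyl]prop-2-en-1-one
Product: 7 1-[4-(benzyloxy)phenyl]-3-[2-hydroxy-4,6-bis(methoxymethoxy)phenyl]propan-1-one
Conditions: H2 (1 atm), RhCl(PPh3)3 (5 mol %), toluene/EtOH, 40 °C
Reagents that add atoms: none
Why: Homogeneous hydrogenation with RhCl(PPh3)3 saturates the disubstituted enone alkene without hydrogenolysis of the aryl benzyl ether and without reduction of the ketone.

Step 5
Reactants: 7 1-[4-(benzyloxy)phenyl]-3-[2-hydroxy-4,6-bis(methoxymethoxy)phenyl]propan-1-one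
Product: 8 (1R)-1-[4-(benzyloxy)phenyl]-3-[2-hydroxy-4,6-bis(methoxymethoxy)phenyl]propan-1-ol
Conditions: RuCl[(R,R)-TsDPEN](p-cymene) (2 mol %), HCO2H/Et3N (5:2), EtOAc, 30 °C
Reagents that add atoms: none
Why: Noyori asymmetric transfer hydrogenation of an aryl alkyl ketone; with the (R,R)-TsDPEN ligand hydride goes to the face that gives the (R)-carbinol (aryl recognised by its CH/pi contact with the arene ligand), and the free phenol and the MOM ethers are tolerated.

Step 6
Reactants: 8 (1R)-1-[4-(benzyloxy)phenyl]-3-[2-hydroxy-4,6-bis(methoxymethoxy)phenyl]propan-1-ol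
Product: 9 (2S)-2-[4-(benzyloxy)phenyl]-5,7-bis(methoxymethoxy)chromane
Conditions: PPh3, DIAD, toluene, −10 °C to rt
Reagents that add atoms: none
Why: Intramolecular Mitsunobu etherification (6-exo-tet); SN2 displacement of the activated benzylic oxygen by the phenol inverts the centre, (R)-carbinol to (2S)-flavan, and the low temperature in toluene is meant to suppress ionisation of the p-benzyloxybenzylic oxyphosphonium ion.

Step 7
Reactants: 9 (2S)-2-[4-(benzyloxy)phenyl]-5,7-bis(methoxymethoxy)chromane
Product: 10 (2S)-8-bromo-2-[4-(benzyloxy)phenyl]-5,7-bis(methoxymethoxy)chromane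
Conditions: NBS (1.0 equiv), CH2Cl2, −78 °C to 0 °C
Reagents that add atoms: N-bromosuccinimide, O=C1CCC(=O)N1Br
Why: Electrophilic aromatic bromination; 5,7-dialkoxyflavans react with NBS at C8 in preference to C6, since the site between the tied-back O1'' and the 7''-oxygen is the less hindered of the two doubly activated positions, and ring E is far less electron-rich.

Step 8
Reactants: 10 (2S)-8-bromo-2-[4-(benzyloxy)phenyl]-5,7-bis(methoxymethoxy)chromane
Product: 12 (2S)-2-[4-(benzyloxy)phenyl]-5,7-bis(methoxymethoxy)chromane-8-carbaldehyde, via 8-lithiochromane 11 (not isolated)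
Conditions: n-BuLi, THF, −78 °C; DMF, −78 °C to 0 °C; aq. NH4Cl
Reagents that add atoms: N,N-dimethylformamide, CN(C)C=O
Why: Bromine–lithium exchange at −78 °C is faster than any deprotonation, and formylation of the aryllithium with DMF fixes the formyl group at C8''.

Step 9
Reactants: 12 (2S)-2-[4-(benzyloxy)phenyl]-5,7-bis(methoxymethoxy)chromane-8-carbaldehyde; 2 1-[2-hydroxy-4,6-bis(benzyloxy)phenyl]ethanone
Product: 13 (E)-1-[2-hydroxy-4,6-bis(benzyloxy)phenyl]-3-[(2S)-2-(4-benzyloxyphenyl)-5,7-bis(methoxymethoxy)chroman-8-yl]prop-2-en-1-one
Conditions: KOH (50 % aq.), EtOH/THF, rt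
Reagents that add atoms: none
Why: Claisen–Schmidt condensation of the acetophenone enolate with a non-enolisable, di-ortho-substituted aldehyde; the chelated 2'-phenoxide and conjugation with ring A favour the open E chalcone over the flavanone.

Step 10
Reactants: 13 (E)-1-[2-hydroxy-4,6-bis(benzyloxy)phenyl]-3-[(2S)-2-(4-benzyloxyphenyl)-5,7-bis(methoxymethoxy)chroman-8-yl]prop-2-en-1-one
Product: 15 5,7-bis(benzyloxy)-3-[(2S)-2-(4-benzyloxyphenyl)-5,7-bis(methoxymethoxy)chroman-8-yl]-4H-chromen-4-one, via beta-keto dimethyl acetal 14 (not isolated)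
Conditions: Tl(NO3)3·3H2O (1.2 equiv), MeOH/HC(OMe)3 (3:1), 0 °C; NaHCO3; then PPTS (0.2 equiv), toluene, 80 °C
Reagents that add atoms: none
Why: This is the oxidative rearrangement of a 2'-hydroxychalcone to an isoflavone, the closest known reaction type being the Tl(NO3)3 isoflavone synthesis. Electrophilic trivalent thallium adds to the enone C=C at the alpha carbon while methanol is captured at the benzylic beta carbon; ring D, anti to the C–Tl bond, then shifts from the beta to the alpha carbon through a bridged phenonium ion as monovalent thallium departs, and the resulting oxocarbenium ion takes up methanol to give acetal 14, in which the C3–C8'' bond exists. Under PPTS one methoxy group leaves and the chelated 2'-phenol attacks the oxocarbenium carbon in a 6-exo-trig closure (O1–C2); loss of the second methanol across C2–C3 gives the chromone 15. No stereocentre is created: the alpha carbon of 14 is a transient centre that becomes sp2, and C2'' is a spectator. The step needs aryl rather than hydride migration, which the three oxygen donors of ring D secure despite its twist, and it needs an oxidant that spares rings A and D as arenes; Tl(NO3)3 is preferred to PhI(OAc)2 or PhI(OH)OTs because trivalent iodine would attack the free C6'' position of the trialkoxyarene. The HNO3 released threatens the two MOM ethers and the C2''–O1'' bond, hence the short contact at 0 °C, the bicarbonate quench before ring closure and the weak acid used for it.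

Step 11
Reactants: 15 5,7-bis(benzyloxy)-3-[(2S)-2-(4-benzyloxyphenyl)-5,7-bis(methoxymethoxy)chroman-8-yl]-4H-chromen-4-one; 16 1-(benzyloxy)-4-iodobenzene
Product: 18 5,7-bis(benzyloxy)-2-(4-benzyloxyphenyl)-3-[(2S)-2-(4-benzyloxyphenyl)-5,7-bis(methoxymethoxy)chroman-8-yl]-4H-chromen-4-one, via 2-chlorozincio isoflavone 17 (not isolated)
Conditions: TMPZnCl·LiCl (1.3 equiv), THF, 0 °C to rt; then 16, Pd(OAc)2 (5 mol %), SPhos (10 mol %), 50 °C
Reagents that add atoms: none
Why: With C3 blocked, C2–H (next to O1, beta to the carbonyl) is the only acidic chromone C–H; its zincation with a hindered zinc amide and Negishi coupling of the 2-zincated chromone with an aryl iodide is established chromone chemistry that tolerates the ethers, and SPhos is used because the coupling site is flanked by the di-ortho-substituted ring D.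

Step 12
Reactants: 18 5,7-bis(benzyloxy)-2-(4-benzyloxyphenyl)-3-[(2S)-2-(4-benzyloxyphenyl)-5,7-bis(methoxymethoxy)chroman-8-yl]-4H-chromen-4-one
Product: 20 (2R,3R)-5,7-bis(benzyloxy)-2-(4-benzyloxyphenyl)-3-hydroxychroman-4-one cis-fused through C2–O7'' and C3–C8'' to (2''S)-2''-(4-benzyloxyphenyl)-5''-hydroxychromane, via flavone 2,3-epoxide 19 (not isolated)
Conditions: (R,R)-Mn(salen)Cl (10 mol %), DMDO (acetone), CH2Cl2, −20 °C; evaporate; HCl, MeOH/THF, rt; evaporate; PPTS, toluene, 40 °C
Reagents that add atoms: dimethyldioxirane, CC1(C)OO1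
Why: Jacobsen–Katsuki oxygen transfer with DMDO as terminal oxidant is a known enantioselective epoxidation of the chromone C2=C3 bond (isoflavones) and of tetrasubstituted chromenes; here the catalyst must place oxygen on the face that makes C3 R [(2R,3R)-19], the remote C2'' giving no bias, and all phenols are masked so that the oxo-manganese species meets no free phenol. Acid then ionises the epoxide at C2 (cation stabilised by O1 and ring B) and cleaves both MOM ethers; the freed 7''-phenol captures the C2 oxocarbenium ion in a 5-exo-trig closure from the face opposite the C3–O bond, the only trajectory that gives a cis-fused 5/6 junction, so C2 (R) is dictated by C3 (R). The final warming with PPTS in toluene removes methanol and converts any C2 methyl ketal into the cyclic aryl ketal 20.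

Step 13
Reactants: 20 (2R,3R)-5,7-bis(benzyloxy)-2-(4-benzyloxyphenyl)-3-hydroxychroman-4-one cis-fused through C2–O7'' and C3–C8'' to (2''S)-2''-(4-benzyloxyphenyl)-5''-hydroxychromane
Product: 21 (2R,3R)-3,5,7-trihydroxy-2-(4-hydroxyphenyl)chroman-4-one cis-fused through C2–O7'' and C3–C8'' to (2''S)-5''-hydroxy-2''-(4-hydroxyphenyl)chromane (CNP0208300.2)
Conditions: H2 (1 atm), Pd/C (10 %), EtOAc/MeOH, rt
Reagents that add atoms: none
Why: Neutral hydrogenolysis of the four aryl benzyl ethers; the quaternary benzylic C2–O and C3–O bonds and the C2''–O1'' bond are hindered and should cleave far more slowly, and the reaction is stopped as soon as the last benzyl group is gone.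

## Compound list

1 | 2',4',6'-trihydroxyacetophenone | CC(=O)c1c(O)cc(O)cc1O | starting material
2 | 1-[2-hydroxy-4,6-bis(benzyloxy)phenyl]ethanone | CC(=O)c1c(O)cc(OCc2ccccc2)cc1OCc1ccccc1 | intermediate
3 | 2,4,6-trihydroxybenzaldehyde | O=Cc1c(O)cc(O)cc1O | starting material
4 | 2-hydroxy-4,6-bis(methoxymethoxy)benzaldehyde | O=Cc1c(O)cc(OCOC)cc1OCOC | intermediate
5 | 1-[4-(benzyloxy)phenyl]ethanone (4'-benzyloxyacetophenone) | CC(=O)c1ccc(OCc2ccccc2)cc1 | starting material
6 | (E)-1-[4-(benzyloxy)phenyl]-3-[2-hydroxy-4,6-bis(methoxymethoxy)phenyl]prop-2-en-1-one | O=C(/C=C/c1c(O)cc(OCOC)cc1OCOC)c1ccc(OCc2ccccc2)cc1 | intermediate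
7 | 1-[4-(benzyloxy)phenyl]-3-[2-hydroxy-4,6-bis(methoxymethoxy)phenyl]propan-1-one | O=C(CCc1c(O)cc(OCOC)cc1OCOC)c1ccc(OCc2ccccc2)cc1 | intermediate
8 | (1R)-1-[4-(benzyloxy)phenyl]-3-[2-hydroxy-4,6-bis(methoxymethoxy)phenyl]propan-1-ol | O[C@H](CCc1c(O)cc(OCOC)cc1OCOC)c1ccc(OCc2ccccc2)cc1 | intermediate
9 | (2S)-2-[4-(benzyloxy)phenyl]-5,7-bis(methoxymethoxy)chromane | COCOc1cc(OCOC)c2c(c1)O[C@H](c1ccc(OCc3ccccc3)cc1)CC2 | intermediate
10 | (2S)-8-bromo-2-[4-(benzyloxy)phenyl]-5,7-bis(methoxymethoxy)chromane | COCOc1cc(OCOC)c2c(c1Br)O[C@H](c1ccc(OCc3ccccc3)cc1)CC2 | intermediate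
11 | (2S)-2-[4-(benzyloxy)phenyl]-8-lithio-5,7-bis(methoxymethoxy)chromane (not isolated) | COCOc1cc(OCOC)c2c(c1[Li])O[C@H](c1ccc(OCc3ccccc3)cc1)CC2 | intermediate
12 | (2S)-2-[4-(benzyloxy)phenyl]-5,7-bis(methoxymethoxy)chromane-8-carbaldehyde | COCOc1cc(OCOC)c2c(c1C=O)O[C@H](c1ccc(OCc3ccccc3)cc1)CC2 | intermediate
13 | (E)-1-[2-hydroxy-4,6-bis(benzyloxy)phenyl]-3-[(2S)-2-(4-benzyloxyphenyl)-5,7-bis(methoxymethoxy)chroman-8-yl]prop-2-en-1-one | O=C(/C=C/c1c(OCOC)cc(OCOC)c2c1O[C@H](c1ccc(OCc3ccccc3)cc1)CC2)c1c(O)cc(OCc2ccccc2)cc1OCc1ccccc1 | intermediate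
14 | 1-[2-hydroxy-4,6-bis(benzyloxy)phenyl]-3,3-dimethoxy-2-[(2S)-2-(4-benzyloxyphenyl)-5,7-bis(methoxymethoxy)chroman-8-yl]propan-1-one, both epimers at the alpha carbon (not isolated) | COC(OC)C(C(=O)c1c(O)cc(OCc2ccccc2)cc1OCc1ccccc1)c1c(OCOC)cc(OCOC)c2c1O[C@H](c1ccc(OCc3ccccc3)cc1)CC2 | intermediate
15 | 5,7-bis(benzyloxy)-3-[(2S)-2-(4-benzyloxyphenyl)-5,7-bis(methoxymethoxy)chroman-8-yl]-4H-chromen-4-one | O=c1c(-c2c(OCOC)cc(OCOC)c3c2O[C@H](c2ccc(OCc4ccccc4)cc2)CC3)coc2cc(OCc3ccccc3)cc(OCc3ccccc3)c12 | intermediate
16 | 1-(benzyloxy)-4-iodobenzene | Ic1ccc(OCc2ccccc2)cc1 | starting material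
17 | chloro{5,7-bis(benzyloxy)-3-[(2S)-2-(4-benzyloxyphenyl)-5,7-bis(methoxymethoxy)chroman-8-yl]-4-oxo-4H-chromen-2-yl}zinc, LiCl complex (not isolated) | O=c1c(-c2c(OCOC)cc(OCOC)c3c2O[C@H](c2ccc(OCc4ccccc4)cc2)CC3)c([Zn]Cl)oc2cc(OCc3ccccc3)cc(OCc3ccccc3)c12 | intermediate
18 | 5,7-bis(benzyloxy)-2-(4-benzyloxyphenyl)-3-[(2S)-2-(4-benzyloxyphenyl)-5,7-bis(methoxymethoxy)chroman-8-yl]-4H-chromen-4-one | O=c1c(-c2c(OCOC)cc(OCOC)c3c2O[C@H](c2ccc(OCc4ccccc4)cc2)CC3)c(-c2ccc(OCc3ccccc3)cc2)oc2cc(OCc3ccccc3)cc(OCc3ccccc3)c12 | intermediate
19 | (2R,3R)-2,3-epoxide of 18: (2R,3R)-5,7-bis(benzyloxy)-2-(4-benzyloxyphenyl)-2,3-epoxy-3-[(2S)-2-(4-benzyloxyphenyl)-5,7-bis(methoxymethoxy)chroman-8-yl]chroman-4-one (not isolated) | O=C1c2c(OCc3ccccc3)cc(OCc3ccccc3)cc2O[C@]3(c4ccc(OCc5ccccc5)cc4)O[C@]13c1c(OCOC)cc(OCOC)c2c1O[C@H](c1ccc(OCc3ccccc3)cc1)CC2 | intermediate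
20 | 5,7,4',4'''-tetra-O-benzyl ether of 21 (free 3-OH and 5''-OH; 2R,3R,2''S) | O=C1c2c(OCc3ccccc3)cc(OCc3ccccc3)cc2O[C@@]2(c3ccc(OCc4ccccc4)cc3)Oc3cc(O)c4c(c3[C@@]12O)O[C@H](c1ccc(OCc3ccccc3)cc1)CC4 | intermediate
21 | (2R,3R)-3,5,7-trihydroxy-2-(4-hydroxyphenyl)chroman-4-one cis-fused through C2–O7'' and C3–C8'' to (2''S)-5''-hydroxy-2''-(4-hydroxyphenyl)chromane (CNP0208300.2) | O=C1c2c(O)cc(O)cc2O[C@@]2(c3ccc(O)cc3)Oc3cc(O)c4c(c3[C@@]12O)O[C@H](c1ccc(O)cc1)CC4 | target

## Step count and least certain steps

Total: 13 steps. Longest linear sequence: 12 steps (steps 2 to 13, from 3).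

**Step 10 (key step).** The most likely failure is attack of trivalent thallium on ring D (thallation or oxidation at the free C6'' position), together with acid damage by the HNO3 released (loss of MOM groups, ionisation at C2''). Both are favoured because oxythallation of an enone whose beta-aryl group is twisted by two ortho substituents is slow.
Fallback, from 2 and 10, back at 15: 2 is condensed with N,N-dimethylformamide dimethyl acetal to the enaminone F1, and iodine in CHCl3 closes it to the 3-iodochromone F2. Compound 10 is lithiated as in step 8 (11) and quenched with 2-isopropoxy-4,4,5,5-tetramethyl-1,3,2-dioxaborolane to give the pinacol boronate F3. Suzuki–Miyaura coupling of F2 with F3 (Pd(OAc)2, SPhos, K3PO4, toluene/water, 80 °C) gives 15. The C3–C8'' bond is then made by cross-coupling, without thallium or strong acid.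

**Step 12.** The most likely failure is weak facial discrimination, because the catalyst must approach a tetrasubstituted alkene whose two faces are screened by the ortho groups of the perpendicular ring D. Slow oxygen transfer would also give time for oxidation of ring D, and the ring-opened cation could undergo an acyl or aryl 1,2-shift before the phenol is released.
Fallback, from 18, back at 20: HCl in MeOH/THF removes both MOM groups to give the bis-phenol flavone F4. DMDO alone (acetone/CH2Cl2, −20 °C) then epoxidises C2=C3 while the 7''-phenol is already in place and captures the epoxide as it opens. This should give 20 together with its (2S,3S) diastereomer F5. Because of C2'' the two are diastereomers and are separated by chromatography. Catalyst control is replaced by separation.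

**Step 11.** The most likely failure is incomplete zincation or slow transmetalation and reductive elimination at a C2 position crowded by the di-ortho-substituted ring D, which would leave 15 unchanged.
Fallback, from 15 and 16, back at 18: iodine–magnesium exchange on 16 (iPrMgCl·LiCl) gives 4-(benzyloxy)phenylmagnesium chloride F6. Its CuBr·SMe2-mediated conjugate addition to 15 in the presence of Me3SiCl gives the 4-silyloxy-2H-chromene F7 (configuration at C2 immaterial). Saegusa–Ito oxidation (Pd(OAc)2, MeCN) re-forms the C2=C3 bond and gives 18.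

**Step 7.** The most likely failure is bromination at C6'' as well as at C8'', since both positions lie between two oxygen substituents and the MOM groups are smaller than the benzyl groups on which the C8 preference is best documented.
Fallback, from 8, back at 12: magnesium-mediated ortho-formylation of the phenol 8 (MgCl2, Et3N, paraformaldehyde, THF, reflux) can only occur at the one free ortho position, the future C8'', and gives the salicylaldehyde F8. Mitsunobu closure as in step 6 then gives 12 directly, bypassing 9, 10 and 11.

**Step 6.** The most likely failure is partial loss of configuration through ionisation of the activated p-benzyloxybenzylic alcohol (SN1 leakage beside the SN2 closure), which would erode the enantiomeric purity of C2''.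
Fallback, from 7, back at 9: PPTS in toluene with removal of water dehydrates the hemiketal form of 7 to the 4H-chromene F9. Asymmetric hydrogenation of its enol ether C=C bond with [Ir(cod)(L)]BArF (L = chiral phosphine–oxazoline, enantiomer chosen to give 2S) under H2 gives 9. The stereocentre then arises by hydrogenation and not by substitution.

## Further compounds

F1 | step 10 | (E)-1-[2-hydroxy-4,6-bis(benzyloxy)phenyl]-3-(dimethylamino)prop-2-en-1-one | CN(C)/C=C/C(=O)c1c(O)cc(OCc2ccccc2)cc1OCc1ccccc1
F2 | step 10 | 5,7-bis(benzyloxy)-3-iodo-4H-chromen-4-one | O=c1c(I)coc2cc(OCc3ccccc3)cc(OCc3ccccc3)c12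
F3 | step 10 | (2S)-2-[4-(benzyloxy)phenyl]-5,7-bis(methoxymethoxy)-8-(4,4,5,5-tetramethyl-1,3,2-dioxaborolan-2-yl)chromane | COCOc1cc(OCOC)c2c(c1B1OC(C)(C)C(C)(C)O1)O[C@H](c1ccc(OCc3ccccc3)cc1)CC2
F4 | step 12 | 5,7-bis(benzyloxy)-2-(4-benzyloxyphenyl)-3-[(2S)-2-(4-benzyloxyphenyl)-5,7-dihydroxychroman-8-yl]-4H-chromen-4-one | O=c1c(-c2c(O)cc(O)c3c2O[C@H](c2ccc(OCc4ccccc4)cc2)CC3)c(-c2ccc(OCc3ccccc3)cc2)oc2cc(OCc3ccccc3)cc(OCc3ccccc3)c12
F5 | step 12 | (2S,3S,2''S) diastereomer of 20 | O=C1c2c(OCc3ccccc3)cc(OCc3ccccc3)cc2O[C@]2(c3ccc(OCc4ccccc4)cc3)Oc3cc(O)c4c(c3[C@]12O)O[C@H](c1ccc(OCc3ccccc3)cc1)CC4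
F6 | step 11 | 4-(benzyloxy)phenylmagnesium chloride | Cl[Mg]c1ccc(OCc2ccccc2)cc1
F7 | step 11 | 5,7-bis(benzyloxy)-2-(4-benzyloxyphenyl)-3-[(2S)-2-(4-benzyloxyphenyl)-5,7-bis(methoxymethoxy)chroman-8-yl]-4-(trimethylsilyloxy)-2H-chromene, both epimers at C2 | C[Si](C)(C)OC1=C(c2c(OCOC)cc(OCOC)c3c2O[C@H](c2ccc(OCc4ccccc4)cc2)CC3)C(c2ccc(OCc3ccccc3)cc2)Oc2cc(OCc3ccccc3)cc(OCc3ccccc3)c12
F8 | step 7 | 3-[(3R)-3-(4-benzyloxyphenyl)-3-hydroxypropyl]-2-hydroxy-4,6-bis(methoxymethoxy)benzaldehyde | O[C@H](CCc1c(O)c(C=O)c(OCOC)cc1OCOC)c1ccc(OCc2ccccc2)cc1
F9 | step 6 | 2-[4-(benzyloxy)phenyl]-5,7-bis(methoxymethoxy)-4H-chromene | COCOc1cc(OCOC)c2c(c1)OC(c1ccc(OCc3ccccc3)cc1)=CC2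
A1 | alternative 1 | 5,7,4',5'',4'''-penta-O-benzyl ether of 21 (2R,3R,2''S) | O=C1c2c(OCc3ccccc3)cc(OCc3ccccc3)cc2O[C@@]2(c3ccc(OCc4ccccc4)cc3)Oc3cc(OCc4ccccc4)c4c(c3[C@@]12O)O[C@H](c1ccc(OCc3ccccc3)cc1)CC4
A2 | alternative 1 | 5,7-bis(benzyloxy)-2-(4-benzyloxyphenyl)-3-[(2S)-5-benzyloxy-2-(4-benzyloxyphenyl)-7-hydroxychroman-8-yl]-4H-chromen-4-one | O=c1c(-c2c(O)cc(OCc3ccccc3)c3c2O[C@H](c2ccc(OCc4ccccc4)cc2)CC3)c(-c2ccc(OCc3ccccc3)cc2)oc2cc(OCc3ccccc3)cc(OCc3ccccc3)c12
A3 | alternative 2 | 3-[2,4-bis(benzyloxy)-6-(methoxymethoxy)benzoyl]-2-(4-benzyloxyphenyl)benzofuran fused at its benzo ring to the (S)-flavan (5''-O-benzyl, 4'''-O-benzyl) | O=C(c1c(OCOC)cc(OCc2ccccc2)cc1OCc1ccccc1)c1c(-c2ccc(OCc3ccccc3)cc2)oc2cc(OCc3ccccc3)c3c(c12)O[C@H](c1ccc(OCc2ccccc2)cc1)CC3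
A4 | alternative 2 | 1,5-bis(benzyloxy)-2-iodo-3-(methoxymethoxy)benzene | COCOc1cc(OCc2ccccc2)cc(OCc2ccccc2)c1I
A5 | alternative 2 | (2S)-5-(benzyloxy)-2-[4-(benzyloxy)phenyl]-8-{[4-(benzyloxy)phenyl]ethynyl}chroman-7-ol | Oc1cc(OCc2ccccc2)c2c(c1C#Cc1ccc(OCc3ccccc3)cc1)O[C@H](c1ccc(OCc3ccccc3)cc1)CC2
A6 | alternative 3 | 2,3-trans-5,7-bis(benzyloxy)-2-(4-benzyloxyphenyl)-3-hydroxy-3-[(2S)-5-benzyloxy-2-(4-benzyloxyphenyl)-7-(methoxymethoxy)chroman-8-yl]chroman-4-one | O=C1c2c(OCc3ccccc3)cc(OCc3ccccc3)cc2O[C@@H](c2ccc(OCc3ccccc3)cc2)[C@@]1(O)c1c(OCOC)cc(OCc2ccccc2)c2c1O[C@H](c1ccc(OCc3ccccc3)cc1)CC2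
A7 | alternative 3 | (E)-1-[2-hydroxy-4,6-bis(benzyloxy)phenyl]-3-(4-benzyloxyphenyl)-2-[(2S)-5-benzyloxy-2-(4-benzyloxyphenyl)-7-(methoxymethoxy)chroman-8-yl]prop-2-en-1-one | O=C(c1c(O)cc(OCc2ccccc2)cc1OCc1ccccc1)/C(c1c(OCOC)cc(OCc2ccccc2)c2c1O[C@H](c1ccc(OCc3ccccc3)cc1)CC2)=C/c1ccc(OCc2ccccc2)cc1
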